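Everything rests on cutting the cyclohexane ring (C1, C10–C14; briarane numbering) across C12–C13 and C10–C11. Its C11–C12 epoxide is read as a cyclohexene, the C14 acetate as a 2-silyloxydiene and quaternary C1 as the enol ether carbon left behind. One catalytic asymmetric Diels–Alder reaction of an acyclic silyloxydiene with (E)-3-bromo-2-methylacrolein, a traceless propyne equivalent, closes this ring, sets C10 and leaves a regiodefined tetrasubstituted enol ether. Grob loss of CHO and Br unveils C11=C12; C1, C2, C14, C11 and C12 are then relayed from C10 (aldol, Evans–Tishchenko, directed epoxidation), and a Nozaki–Hiyama–Kishi closure builds the ten-membered ring and butenolide together.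

Key step: step 4

Remarks on the chemistry:
- Locants are those of the briarane skeleton: ring A = C1, C10, C11, C12, C13, C14 (acetate on C14, epoxide C11–C12, methyl C15 on C1, methyl C20 on C11); ten-membered ring = C1 to C10; butenolide = C7, C8, C17, C19(=O), O; methyl C16 on C5, methyl C18 on C17. A descriptor at a given carbon can change along the route only because substituent priorities change.
- The (S)-oxazaborolidinium catalyst in step 4 is assumed to show the sense of induction known for 2-methylacrolein; if it is the opposite, the (R)-catalyst is used.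
- 23 and 24 are carried as mixtures at C8/C17; both centres become sp2 in 25.

Step 1
Reactants: 1 3-[(tert-butyldimethylsilyl)oxy]propanal; 2 diethyl (3-oxobutan-2-yl)phosphonate
Product: 3 (E)-6-[(tert-butyldimethylsilyl)oxy]-3-methylhex-3-en-2-one
Conditions: Ba(OH)2, THF/H2O (40:1), rt
Reagents that add atoms: none
Why: Horner–Wadsworth–Emmons olefination under mild Ba(OH)2 activation tolerates the β-silyloxy aldehyde and should give the (E)-trisubstituted enone, with the acetyl group trans to the new chain.

Step 2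
Reactants: 3 (E)-6-[(tert-butyldimethylsilyl)oxy]-3-methylhex-3-en-2-one
Product: 4 (E)-2,6-bis[(tert-butyldimethylsilyl)oxy]-3-methylhexa-1,3-diene
Conditions: LiN(iPr)2, THF, −78 °C; TBSOTf, −78 → 0 °C
Reagents that add atoms: tert-butyldimethylsilyl trifluoromethanesulfonate, CC(C)(C)[Si](C)(C)OS(=O)(=O)C(F)(F)F
Why: Kinetic deprotonation of the methyl ketone at the α′-methyl group and O-silylation of the cross-conjugated lithium dienolate (silyl enol ether formation) should give the 2-silyloxydiene with the E-alkene untouched.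

Step 3
Reactants: 5 methacrolein
Product: 7 (E)-3-bromo-2-methylprop-2-enal, via 2,3-dibromo-2-methylpropanal 6 (not isolated)
Conditions: Br2, CH2Cl2, 0 °C; then Et3N, 0 °C → rt
Reagents that add atoms: bromine, BrBr
Why: Bromine addition to the enal followed by E2 dehydrobromination of the non-enolisable dibromo aldehyde should give the β-bromo enal, the E-isomer (Br trans to CHO) being favoured under the amine conditions.

Step 4
Reactants: 4 (E)-2,6-bis[(tert-butyldimethylsilyl)oxy]-3-methylhexa-1,3-diene; 7 (E)-3-bromo-2-methylprop-2-enal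
Product: 8 (1S,2R,6R)-6-bromo-4-[(tert-butyldimethylsilyl)oxy]-2-{2-[(tert-butyldimethylsilyl)oxy]ethyl}-1,3-dimethylcyclohex-3-ene-1-carbaldehyde
Conditions: (S)-3,3-diphenyl-1-(o-tolyl)tetrahydro-1H,3H-pyrrolo[1,2-c][1,3,2]oxazaborole (20 mol %), HNTf2 (18 mol %), CH2Cl2, −78 → −40 °C; Et3N quench
Reagents that add atoms: none
Why: The triflimide-activated oxazaborolidinium binds the formyl oxygen of 7 (with the formyl C–H···O contact) and lowers its LUMO, so the silyloxydiene adds in a concerted but asynchronous suprafacial [4+2] cycloaddition in which C13, the terminus with the largest HOMO coefficient next to the silyloxy carbon, bonds to the β-carbon C12 ahead of C10 to the α-carbon C11. Ring A (C1, C10–C14) closes in this single [4+2] event, a six-membered carbocycle formed by two σ-bonds between the diene termini and the dienophile carbons; the closest known reaction type is the oxazaborolidinium-catalysed Diels–Alder reaction of 2-silyloxybutadienes with 2-methyl- or 2-bromoacrolein. C10 is set by the catalyst, which shields one face of the s-trans enal, combined with the endo orientation of the formyl group; C11 and C12 follow stereospecifically from that endo mode (CHO cis to the C9 chain, which sits outside on the E-diene) and from the E-geometry of 7 (Br trans to CHO). The step needs regio-, endo- and enantiofacial selectivity: regiochemistry is secured by the OTBS group and reinforced by the terminal alkyl group, endo preference by secondary overlap with the bound formyl group, and face selectivity by the rigid two-point binding of the α-substituted enal. Endo/exo leakage matters because both adducts converge on 9 with opposite configuration at C10.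

Step 5
Reactants: 8 Diels–Alder adduct
Product: 9 tert-butyl{[(3S)-3-{2-[(tert-butyldimethylsilyl)oxy]ethyl}-2,4-dimethylcyclohexa-1,4-dien-1-yl]oxy}dimethylsilane
Conditions: NaOMe, THF/MeOH (10:1), −20 → 0 °C
Reagents that add atoms: none
Why: Grob fragmentation: methoxide adds to the non-enolisable aldehyde and the hemiacetal alkoxide expels methyl formate while bromide leaves from the anti-periplanar (trans-diaxial) position, so the alkene should appear only between C11 and C12 and C10 stays untouched.

Step 6
Reactants: 10 nerol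
Product: 11 1-methoxy-4-({[(2Z)-3,7-dimethylocta-2,6-dien-1-yl]oxy}methyl)benzene
Conditions: NaH, 4-methoxybenzyl chloride, Bu4NI (cat.), THF/DMF, 0 °C → rt
Reagents that add atoms: 4-methoxybenzyl chloride, COc1ccc(CCl)cc1
Why: Williamson etherification of the primary allylic alkoxide leaves the Z-alkene unchanged.

Step 7
Reactants: 11 neryl 4-methoxybenzyl ether
Product: 12 2-{(3Z)-5-[(4-methoxybenzyl)oxy]-3-methylpent-3-en-1-yl}-3,3-dimethyloxirane (racemic)
Conditions: mCPBA (1.05 equiv), NaHCO3, CH2Cl2, −20 → 0 °C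
Reagents that add atoms: 3-chloroperbenzoic acid, O=C(OO)c1cccc(Cl)c1
Why: Prilezhaev epoxidation should select the more electron-rich distal trisubstituted alkene over the alkene deactivated by the allylic ether oxygen; the epoxide configuration is irrelevant.

Step 8
Reactants: 12 distal epoxide
Product: 13 (4Z)-6-[(4-methoxybenzyl)oxy]-4-methylhex-4-enal
Conditions: H5IO6, THF/H2O, 0 °C
Reagents that add atoms: none
Why: Periodic acid opens the epoxide to the diol and cleaves it (Malaprade-type glycol cleavage) to the aldehyde and acetone without touching the Z-alkene.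

Step 9
Reactants: 9 silyloxy cyclohexadiene; 13 (4Z)-6-[(4-methoxybenzyl)oxy]-4-methylhex-4-enal
Product: 15 aldol adduct (β-hydroxy ketone; 1S 2S 10S), via lithium enolate 14 (not isolated)
Conditions: MeLi, THF, 0 °C → rt; ZnCl2, −78 °C; 13, −78 °C; aq. NH4Cl
Reagents that add atoms: none
Why: MeLi cleavage of the silyl enol ether should give the enolate only at C1 (Stork–House), and the zinc enolate aldol through a closed Zimmerman–Traxler chair adds the aldehyde anti to the pseudoaxial C9 chain on C10 (sets quaternary C1) with the aldehyde chain equatorial, so the C2 hydroxyl ends anti to ring carbon C10 (sets C2).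

Step 10
Reactants: 15 aldol adduct; 16 3-methylbut-2-enal
Product: 17 C14 alcohol C2 3-methylbut-2-enoate (1R 2S 10S 14S)
Conditions: SmI2 (20 mol %), 16 (6 equiv), THF, −10 °C
Reagents that add atoms: none
Why: Evans–Tishchenko reduction: the samarium-bound hemiacetal of 16 on the C2 hydroxyl delivers hydride intramolecularly to the C14 ketone through a bridged chair, which should give the 1,3-anti relationship (14S) and leave the oxidised aldehyde as the C2 ester.

Step 11
Reactants: 17 C14 alcohol
Product: 18 C14 acetate (1S 2S 10S 14S)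
Conditions: Ac2O, DMAP, Et3N, CH2Cl2, rt
Reagents that add atoms: acetic anhydride, CC(=O)OC(C)=O
Why: DMAP-catalysed acylation of the hindered secondary alcohol is faster than 1,3-acyl migration of the neighbouring ester.

Step 12
Reactants: 18 C14 acetate
Product: 19 C8 primary alcohol (1S 2S 10S 14S)
Conditions: HF·pyridine, pyridine, THF, 0 °C → rt
Reagents that add atoms: none
Why: Fluoride-mediated desilylation removes the primary silyl ether while both esters, the 4-methoxybenzyl ether and the alkenes survive.

Step 13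
Reactants: 19 C8 primary alcohol
Product: 20 C11–C12 epoxy alcohol (1S 2S 10R 11R 12S 14S)
Conditions: VO(acac)2 (5 mol %), t-BuOOH, CH2Cl2, 0 °C → rt
Reagents that add atoms: tert-butyl hydroperoxide, CC(C)(C)OO
Why: Vanadium-catalysed hydroxyl-directed epoxidation: the vanadate ester of the bishomoallylic C8 alcohol reaches only the ring face that carries the C9 chain, so oxygen should be delivered cis to that chain (11R, 12S), the alkenes without a nearby hydroxyl stay intact, and the tether cannot reach the rear of C11 to open the epoxide.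

Step 14
Reactants: 20 epoxy alcohol
Product: 21 C8 aldehyde
Conditions: Dess–Martin periodinane, NaHCO3, CH2Cl2, rt
Reagents that add atoms: none
Why: Buffered Dess–Martin oxidation converts the primary alcohol to the aldehyde without acid that could open the epoxide.

Step 15
Reactants: 21 C8 aldehyde; 22 methyl propanoate
Product: 23 β-hydroxy ester (mixture at C8 and C17)
Conditions: LiN(iPr)2, 22, THF, −78 °C; then 21, −78 °C; aq. NH4Cl
Reagents that add atoms: none
Why: Aldol addition of the ester lithium enolate to the aldehyde at −78 °C is much faster than attack on the acetate, the enoate or the epoxide; the two new centres are removed later.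

Step 16
Reactants: 23 β-hydroxy ester
Product: 24 β-keto ester (mixture at C17)
Conditions: Dess–Martin periodinane, NaHCO3, CH2Cl2, rt
Reagents that add atoms: none
Why: Dess–Martin oxidation of the secondary alcohol gives the β-keto ester under neutral conditions.

Step 17
Reactants: 24 β-keto ester
Product: 25 (Z)-enol triflate
Conditions: NaH, THF, 0 °C; PhNTf2, 0 °C → rt
Reagents that add atoms: N-phenylbis(trifluoromethanesulfonimide), O=S(=O)(N(c1ccccc1)S(=O)(=O)C(F)(F)F)C(F)(F)F
Why: The sodium chelate of the β-keto ester fixes the enolate oxygen cis to the ester, so O-triflation should give the Z-enol triflate needed for later lactonisation.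

Step 18
Reactants: 25 (Z)-enol triflate
Product: 26 C7 allylic alcohol
Conditions: DDQ, CH2Cl2/pH 7 buffer (10:1), 0 °C
Reagents that add atoms: none
Why: Oxidative cleavage of the 4-methoxybenzyl ether by DDQ is neutral and spares the enol triflate, the epoxide and the esters.

Step 19
Reactants: 26 C7 allylic alcohol
Product: 27 (Z)-enal
Conditions: Dess–Martin periodinane, NaHCO3, CH2Cl2, 0 °C
Reagents that add atoms: none
Why: Buffered Dess–Martin oxidation gives the Z-enal without the acid or base that would isomerise it to the E-isomer.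

Step 20
Reactants: 27 (Z)-enal
Product: 29 Malayenolide D, via seco hydroxy ester 28 (not isolated)
Conditions: CrCl2 (10 equiv), NiCl2 (5 mol %), DMF/THF, rt, 0.002 M, slow addition
Reagents that add atoms: none
Why: Nozaki–Hiyama–Kishi reaction: zerovalent nickel inserts into the alkenyl triflate, the alkenylchromium adds to the aldehyde with retention of both alkene geometries to close the ten-membered ring at C7–C8, and the chromium alkoxide lactonises onto the cis methyl ester; the 7S centre (Re-face addition) rests on substrate control, with the aldehyde oxygen expected to point away from the forming ring.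

Compound list
1 | 3-[(tert-butyldimethylsilyl)oxy]propanal | O=CCCO[Si](C)(C)C(C)(C)C | starting material
2 | diethyl (3-oxobutan-2-yl)phosphonate | CCOP(=O)(OCC)C(C)C(C)=O | starting material
3 | (E)-6-[(tert-butyldimethylsilyl)oxy]-3-methylhex-3-en-2-one | CC(=O)/C(C)=C/CCO[Si](C)(C)C(C)(C)C | intermediate
4 | (E)-2,6-bis[(tert-butyldimethylsilyl)oxy]-3-methylhexa-1,3-diene | C=C(O[Si](C)(C)C(C)(C)C)/C(C)=C/CCO[Si](C)(C)C(C)(C)C | intermediate
5 | methacrolein (2-methylprop-2-enal) | CC(=C)C=O | starting material
6 | 2,3-dibromo-2-methylpropanal | CC(Br)(CBr)C=O | intermediate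
7 | (E)-3-bromo-2-methylprop-2-enal | O=C/C(C)=C/Br | intermediate
8 | (1S,2R,6R)-6-bromo-4-[(tert-butyldimethylsilyl)oxy]-2-{2-[(tert-butyldimethylsilyl)oxy]ethyl}-1,3-dimethylcyclohex-3-ene-1-carbaldehyde (briarane locants 10R,11S,12R; CHO cis to the C9 chain, Br trans to CHO) | CC1=C(O[Si](C)(C)C(C)(C)C)C[C@@H](Br)[C@](C)(C=O)[C@@H]1CCO[Si](C)(C)C(C)(C)C | intermediate
9 | tert-butyl{[(3S)-3-{2-[(tert-butyldimethylsilyl)oxy]ethyl}-2,4-dimethylcyclohexa-1,4-dien-1-yl]oxy}dimethylsilane (10S) | CC1=C(O[Si](C)(C)C(C)(C)C)CC=C(C)[C@@H]1CCO[Si](C)(C)C(C)(C)C | intermediate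
10 | nerol, (2Z)-3,7-dimethylocta-2,6-dien-1-ol | OC/C=C(/C)CCC=C(C)C | starting material
11 | 1-methoxy-4-({[(2Z)-3,7-dimethylocta-2,6-dien-1-yl]oxy}methyl)benzene | COc1ccc(COC/C=C(/C)CCC=C(C)C)cc1 | intermediate
12 | 2-{(3Z)-5-[(4-methoxybenzyl)oxy]-3-methylpent-3-en-1-yl}-3,3-dimethyloxirane (racemic) | COc1ccc(COC/C=C(/C)CCC2OC2(C)C)cc1 | intermediate
13 | (4Z)-6-[(4-methoxybenzyl)oxy]-4-methylhex-4-enal | COc1ccc(COC/C=C(/C)CCC=O)cc1 | intermediate
14 | lithium (3S)-3-{2-[(tert-butyldimethylsilyl)oxy]ethyl}-2,4-dimethylcyclohexa-1,4-dien-1-olate | CC1=C(O[Li])CC=C(C)[C@@H]1CCO[Si](C)(C)C(C)(C)C | intermediate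
15 | (5S,6S)-5-{2-[(tert-butyldimethylsilyl)oxy]ethyl}-6-{(1S,4Z)-1-hydroxy-6-[(4-methoxybenzyl)oxy]-4-methylhex-4-en-1-yl}-4,6-dimethylcyclohex-3-en-1-one (briarane 1S,2S,10S) | O=C1CC=C(C)[C@H](CCO[Si](C)(C)C(C)(C)C)[C@@]1(C)[C@@H](O)CC/C(C)=C\COCc1ccc(OC)cc1 | intermediate
16 | 3-methylbut-2-enal | CC(C)=CC=O | starting material
17 | (1S,4Z)-1-[(1R,2S,6S)-2-{2-[(tert-butyldimethylsilyl)oxy]ethyl}-6-hydroxy-1,3-dimethylcyclohex-3-en-1-yl]-6-[(4-methoxybenzyl)oxy]-4-methylhex-4-en-1-yl 3-methylbut-2-enoate (briarane 1R,2S,10S,14S; OH cis to the C2 side chain) | O[C@H]1CC=C(C)[C@H](CCO[Si](C)(C)C(C)(C)C)[C@@]1(C)[C@@H](OC(=O)C=C(C)C)CC/C(C)=C\COCc1ccc(OC)cc1 | intermediate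
18 | (1S,4Z)-1-[(1S,2S,6S)-6-acetoxy-2-{2-[(tert-butyldimethylsilyl)oxy]ethyl}-1,3-dimethylcyclohex-3-en-1-yl]-6-[(4-methoxybenzyl)oxy]-4-methylhex-4-en-1-yl 3-methylbut-2-enoate | CC(=O)O[C@H]1CC=C(C)[C@H](CCO[Si](C)(C)C(C)(C)C)[C@@]1(C)[C@@H](OC(=O)C=C(C)C)CC/C(C)=C\COCc1ccc(OC)cc1 | intermediate
19 | (1S,4Z)-1-[(1S,2S,6S)-6-acetoxy-2-(2-hydroxyethyl)-1,3-dimethylcyclohex-3-en-1-yl]-6-[(4-methoxybenzyl)oxy]-4-methylhex-4-en-1-yl 3-methylbut-2-enoate | CC(=O)O[C@H]1CC=C(C)[C@H](CCO)[C@@]1(C)[C@@H](OC(=O)C=C(C)C)CC/C(C)=C\COCc1ccc(OC)cc1 | intermediate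
20 | epoxy alcohol: 19 with a C11–C12 epoxide cis to the C9 chain and trans to the C14 acetate (briarane 1S,2S,10R,11R,12S,14S) | CC(=O)O[C@H]1C[C@@H]2O[C@]2(C)[C@H](CCO)[C@@]1(C)[C@@H](OC(=O)C=C(C)C)CC/C(C)=C\COCc1ccc(OC)cc1 | intermediate
21 | epoxy aldehyde: 20 with C8 oxidised to CHO (1S,2S,10R,11R,12S,14S) | CC(=O)O[C@H]1C[C@@H]2O[C@]2(C)[C@H](CC=O)[C@@]1(C)[C@@H](OC(=O)C=C(C)C)CC/C(C)=C\COCc1ccc(OC)cc1 | intermediate
22 | methyl propanoate | CCC(=O)OC | starting material
23 | β-hydroxy ester: side chain on C10 is CH2–CH(OH)–CH(CH3)–CO2CH3 (mixture at C8 and C17; other centres as 21) | CC(=O)O[C@H]1C[C@@H]2O[C@]2(C)[C@H](CC(O)C(C)C(=O)OC)[C@@]1(C)[C@@H](OC(=O)C=C(C)C)CC/C(C)=C\COCc1ccc(OC)cc1 | intermediate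
24 | β-keto ester: side chain on C10 is CH2–C(=O)–CH(CH3)–CO2CH3 (mixture at C17) | CC(=O)O[C@H]1C[C@@H]2O[C@]2(C)[C@H](CC(=O)C(C)C(=O)OC)[C@@]1(C)[C@@H](OC(=O)C=C(C)C)CC/C(C)=C\COCc1ccc(OC)cc1 | intermediate
25 | (Z)-enol triflate: side chain on C10 is CH2–C(OTf)=C(CH3)–CO2CH3 with OTf cis to the ester; C7 as 4-methoxybenzyl ether | CC(=O)O[C@H]1C[C@@H]2O[C@]2(C)[C@H](C/C(OS(=O)(=O)C(F)(F)F)=C(\C)C(=O)OC)[C@@]1(C)[C@@H](OC(=O)C=C(C)C)CC/C(C)=C\COCc1ccc(OC)cc1 | intermediate
26 | C7 allylic alcohol (5Z) with the (Z)-enol triflate | CC(=O)O[C@H]1C[C@@H]2O[C@]2(C)[C@H](C/C(OS(=O)(=O)C(F)(F)F)=C(\C)C(=O)OC)[C@@]1(C)[C@@H](OC(=O)C=C(C)C)CC/C(C)=C\CO | intermediate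
27 | (5Z)-enal at C7 with the (Z)-enol triflate (1S,2S,10R,11R,12S,14S) | CC(=O)O[C@H]1C[C@@H]2O[C@]2(C)[C@H](C/C(OS(=O)(=O)C(F)(F)F)=C(\C)C(=O)OC)[C@@]1(C)[C@@H](OC(=O)C=C(C)C)CC/C(C)=C\C=O | intermediate
28 | seco hydroxy ester: ten-membered ring closed at C7–C8, 7S hydroxyl, exocyclic C8=C17 with CO2CH3 cis to C7 | CC(=O)O[C@H]1C[C@@H]2O[C@]2(C)[C@@H]2C/C(=C(\C)C(=O)OC)[C@@H](O)/C=C(/C)CC[C@H](OC(=O)C=C(C)C)[C@@]12C | intermediate
29 | Malayenolide D (1S,2S,5Z,7S,10R,11R,12S,14S) | CC(=O)O[C@H]1C[C@@H]2O[C@]2(C)[C@@H]2CC3=C(C)C(=O)O[C@H]3/C=C(/C)CC[C@H](OC(=O)C=C(C)C)[C@@]12C | target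

Total step count: 20. Longest linear sequence: 16 steps (1, 2, 4, 5, 9–20).

Steps most likely to fail

Step 4. The trisubstituted β-bromo enal may add too slowly, the enol ether may instead attack the activated aldehyde in a Mukaiyama-type addition, and leakage between endo and exo orientation would show up after step 5 as loss of enantiomeric purity at C10. The fallback sets out from 4 and comes back at 9. Propiolic acid and 3,5-dimethylpyrazole are condensed (DCC) to 1-(3,5-dimethyl-1H-pyrazol-1-yl)prop-2-yn-1-one F1. Diene 4 and this alkyne dienophile are joined in a catalytic asymmetric Diels–Alder reaction under Cu(NTf2)2 (divalent copper) with a chiral 3-(2-naphthyl)alanine amide ligand; an alkyne has no endo/exo issue and the acyl group again ends on C11, giving the acylpyrazole cyclohexadiene F2. LiBH4 reduces the activated amide to the allylic alcohol F3, SO3·pyridine gives the sulfate monoester F4, and LiAlH4 displaces sulfate without allylic transposition to return 9.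

Step 20. Ring closure may lose to oligomerisation, the Z-enal may isomerise on the Lewis-acidic chromium salts, and addition may occur on the wrong face of the C7 aldehyde. The fallback sets out from 27 and comes back at 29. The closure is run as written and the 7-epimeric lactone F5 is not discarded: TBSOTf/Et3N converts it into the aromatic 2-silyloxyfuran F6, in which C7 is trigonal. Desilylative protonation at C7 (Bu4NF/AcOH, −78 °C) from the less hindered face, or base equilibration of the butenolide, then returns 29, and unchanged F5 is recycled.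

Step 9. Cleavage of the hindered silyl enol ether may be incomplete, the basic enolate may deprotonate the enolisable aldehyde, the congested aldolate may revert, and the C2 configuration may be poorly controlled. The fallback sets out from 9 and comes back at 15. NBS converts 9 into the α-bromo ketone F7 (bromine on C1, configuration irrelevant). SmI2 (2 equiv, THF, −78 °C) then generates the samarium enolate only at C1 (Reformatsky-type aldol), which adds to 13 through a chelated chair on the face opposite the C9 chain; the trivalent samarium aldolate is not basic and does not revert, and work-up gives 15.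

Further compounds
F1 | step 4 | 1-(3,5-dimethyl-1H-pyrazol-1-yl)prop-2-yn-1-one | C#CC(=O)n1nc(C)cc1C
F2 | step 4 | [(6R)-4-[(tert-butyldimethylsilyl)oxy]-6-{2-[(tert-butyldimethylsilyl)oxy]ethyl}-5-methylcyclohexa-1,4-dien-1-yl](3,5-dimethyl-1H-pyrazol-1-yl)methanone | CC1=C(O[Si](C)(C)C(C)(C)C)CC=C(C(=O)n2nc(C)cc2C)[C@@H]1CCO[Si](C)(C)C(C)(C)C
F3 | step 4 | [(6S)-4-[(tert-butyldimethylsilyl)oxy]-6-{2-[(tert-butyldimethylsilyl)oxy]ethyl}-5-methylcyclohexa-1,4-dien-1-yl]methanol | CC1=C(O[Si](C)(C)C(C)(C)C)CC=C(CO)[C@@H]1CCO[Si](C)(C)C(C)(C)C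
F4 | step 4 | hydrogen sulfate monoester of F3 | CC1=C(O[Si](C)(C)C(C)(C)C)CC=C(COS(=O)(=O)O)[C@@H]1CCO[Si](C)(C)C(C)(C)C
F5 | step 20 | 7-epi-Malayenolide D (7R) | CC(=O)O[C@H]1C[C@@H]2O[C@]2(C)[C@@H]2CC3=C(C)C(=O)O[C@@H]3/C=C(/C)CC[C@H](OC(=O)C=C(C)C)[C@@]12C
F6 | step 20 | 2-(tert-butyldimethylsilyloxy)furan derived from the butenolide (C7 trigonal) | CC(=O)O[C@H]1C[C@@H]2O[C@]2(C)[C@@H]2Cc3c(C)c(O[Si](C)(C)C(C)(C)C)oc3/C=C(/C)CC[C@H](OC(=O)C=C(C)C)[C@@]12C
F7 | step 9 | (5S)-6-bromo-5-{2-[(tert-butyldimethylsilyl)oxy]ethyl}-4,6-dimethylcyclohex-3-en-1-one (either configuration at C6) | O=C1CC=C(C)[C@H](CCO[Si](C)(C)C(C)(C)C)C1(C)Br
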